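The route rests on disconnecting the C4–CH3 bond of the furan-2,5-dione (maleic anhydride) ring. The key step exploits that ring's tetrasubstituted C3=C4 alkene, where C3 bears the C16 chain and C4 only a methyl group. A (3+2) cycloaddition joins the carbon of diazomethane to C4 and its terminal nitrogen to C3 of the corresponding monoalkylmaleic anhydride, so the methyl carbon arrives inside a cis-fused 1-pyrazoline. Loss of N2 with a hydrogen shift then regenerates the alkene. The precursor is (S)-2-(15-acetoxyhexadecyl)maleic anhydride, assembled by palladium-catalysed dicarbonylation of a terminal alkyne whose acetoxy stereocentre derives from (S)-but-3-yn-2-ol.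

Key step: step 6

Remark on the chemistry: ring atoms are numbered O1, C2, C3 (chain-bearing), C4, C5; the cycloadduct can only be cis-fused and should form as both cis-fused diastereomers relative to the remote acetoxy centre (one is drawn), which is immaterial because both ring-fusion centres vanish in step 7.

Step 1
Reactants: 1 (S)-but-3-yn-2-ol; 2 1-bromotetradecane
Product: 4 (S)-octadec-3-yn-2-ol, via dilithiated (S)-but-3-yn-2-ol 3 (not isolated)
Conditions: n-BuLi (2.1 equiv), THF, −78 → 0 °C; then 2, DMPU, 0 °C → rt; H2O
Reagents that add atoms: 1-bromotetradecane, CCCCCCCCCCCCCCBr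
Why: Acetylide alkylation: in the C,O-dianion the acetylide carbon is far more nucleophilic than the lithium alkoxide, so SN2 displacement on the primary bromide should extend the chain at carbon only, and the carbinol stereocentre brought in with 1 is not touched.

Step 2
Reactants: 4 (S)-octadec-3-yn-2-ol
Product: 6 (S)-octadec-17-yn-2-ol, via dipotassium acetylide alkoxide 5 (not isolated)
Conditions: KH (4 equiv), H2N(CH2)3NH2, 0 °C → rt; then H2O, 0 °C
Reagents that add atoms: none
Why: Alkyne zipper reaction: potassium 3-aminopropylamide should walk the triple bond along the chain by repeated propargyl–allenyl proton shifts until the terminal acetylide, the thermodynamic sink, is reached, while the neighbouring alkoxide suppresses deprotonation of the carbinol C–H so that the (S) centre is retained.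

Step 3
Reactants: 6 (S)-octadec-17-yn-2-ol; 7 acetic anhydride
Product: 8 (S)-octadec-17-yn-2-yl acetate
Conditions: Ac2O, pyridine, DMAP (cat.), CH2Cl2, 0 °C → rt
Reagents that add atoms: acetic anhydride, CC(=O)OC(C)=O
Why: DMAP-catalysed O-acylation (nucleophilic catalysis) installs the acetate of the target with retention, since the C–O bond of the stereocentre is not broken and the terminal alkyne is inert.

Step 4
Reactants: 8 (S)-octadec-17-yn-2-yl acetate; 9 carbon monoxide
Product: 10 (S)-2-(15-acetoxyhexadecyl)maleic anhydride [(S)-16-(2,5-dioxo-2,5-dihydrofuran-3-yl)hexadecan-2-yl acetate]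
Conditions: PdI2 (1 mol %), KI (10 mol %), CO/air (4:1, ca. 40 atm, autoclave), 1,4-dioxane–H2O, 80 °C
Reagents that add atoms: carbon monoxide, [C-]#[O+]; water, O
Why: Oxidative dicarbonylation of a 1-alkyne catalysed by PdI2/KI: syn addition of a palladium–carboxyl unit (from CO and water on divalent palladium) across the triple bond, CO insertion and ring closure on the acyl palladium should give the cis-dicarbonylated alkene directly as the anhydride, air returning zerovalent palladium to divalent palladium, and the near-neutral medium leaves the acetate and its stereocentre alone.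

Step 5
Reactants: 11 N-methyl-N-nitroso-p-toluenesulfonamide
Product: 12 diazomethane (dry ethereal solution, used at once)
Conditions: KOH, H2O, 2-(2-ethoxyethoxy)ethanol, Et2O, 65 °C bath, co-distillation into a cooled receiver; distillate dried over KOH pellets (blast shield, smooth joints)
Reagents that add atoms: none
Why: Base-induced cleavage of the N-nitrososulfonamide (standard diazomethane generation) releases CH2N2, which co-distils with ether while the high-boiling alcohol stays behind, so the solution carries no nucleophile that could open the anhydride in step 6.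

Step 6
Reactants: 10 (S)-2-(15-acetoxyhexadecyl)maleic anhydride; 12 diazomethane
Product: 13 (2S)-16-(4,6-dioxo-3,3a,4,6-tetrahydro-6aH-furo[3,4-c]pyrazol-6a-yl)hexadecan-2-yl acetate (cis-fused 1-pyrazoline; N on the chain-bearing ring-fusion carbon, the new CH2 on the other)
Conditions: 12 (ca. 2 equiv), dry Et2O, 0 °C → rt, dark; excess swept out with N2; evaporation below 25 °C, crude used directly
Reagents that add atoms: diazomethane, C=[N+]=[N-]
Why: This is a concerted, suprafacial 1,3-dipolar (Huisgen) cycloaddition in which the nucleophilic carbon of the dipole bonds to C4 of the electron-poor ring alkene slightly ahead of N–C3 bond formation. The closest known reaction type is the addition of diazoalkanes to citraconic anhydride, citraconimides, citraconate esters and α-substituted acrylates, which gives 1-pyrazolines with nitrogen on the substituted carbon. The pyrazoline ring is closed intermolecularly as a (3+2) annulation onto the existing anhydride ring, the C4–CH2 and C3–N bonds forming in the same step to give a bicyclo[3.3.0] framework. The two new stereocentres at C3 and C4 are set cis to each other by suprafacial addition to the ring-constrained alkene, whereas the remote acetoxy centre gives no facial bias, which does not matter because both centres are destroyed in step 7. The step needs regioselectivity, secured by the unsubstituted and less hindered C4 accepting the carbon terminus while the C3 chain disfavours the reverse orientation, and chemoselectivity for C=C over the anhydride carbonyls and the acetate, secured by the two flanking carbonyl groups that activate the alkene and by dry, alcohol-free diazomethane at low temperature. Because C3 is quaternary, the acidic α-hydrogen needed for tautomerisation to an unreactive 2-pyrazoline is absent.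

Step 7
Reactants: 13 cis-fused 1-pyrazoline adduct
Product: 14 (S)-2-(15-acetoxyhexadecyl)-3-methylmaleic anhydride [(S)-16-(4-methyl-2,5-dioxo-2,5-dihydrofuran-3-yl)hexadecan-2-yl acetate], the target
Conditions: toluene, 110 °C, until N2 evolution ceases
Reagents that add atoms: none
Why: Pyrazoline thermolysis: extrusion of N2 from the 3-acyl-1-pyrazoline breaks the C3–N and CH2–N bonds while the C4 hydrogen shifts to the exocyclic carbon, which becomes the methyl group as the conjugated C3=C4 bond is re-formed, so both temporary stereocentres vanish and the acetoxy centre is not involved.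

Compound list
1 | (S)-but-3-yn-2-ol | C[C@H](O)C#C | starting material
2 | 1-bromotetradecane | CCCCCCCCCCCCCCBr | starting material
3 | dilithiated (S)-but-3-yn-2-ol (C4 acetylide, O2 alkoxide, dilithium salt) | C[C@H]([O-])C#[C-].[Li+].[Li+] | intermediate
4 | (S)-octadec-3-yn-2-ol | C[C@H](O)C#CCCCCCCCCCCCCCC | intermediate
5 | dipotassium salt of (S)-octadec-17-yn-2-ol (C18 acetylide, O2 alkoxide) | C[C@H]([O-])CCCCCCCCCCCCCCC#[C-].[K+].[K+] | intermediate
6 | (S)-octadec-17-yn-2-ol | C[C@H](O)CCCCCCCCCCCCCCC#C | intermediate
7 | acetic anhydride | CC(=O)OC(C)=O | starting material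
8 | (S)-octadec-17-yn-2-yl acetate | CC(=O)O[C@@H](C)CCCCCCCCCCCCCCC#C | intermediate
9 | carbon monoxide | [C-]#[O+] | starting material
10 | (S)-2-(15-acetoxyhexadecyl)maleic anhydride, i.e. (S)-16-(2,5-dioxo-2,5-dihydrofuran-3-yl)hexadecan-2-yl acetate | CC(=O)O[C@@H](C)CCCCCCCCCCCCCCC1=CC(=O)OC1=O | intermediate
11 | N-methyl-N-nitroso-p-toluenesulfonamide | CN(N=O)S(=O)(=O)c1ccc(C)cc1 | starting material
12 | diazomethane | C=[N+]=[N-] | intermediate
13 | (2S)-16-(4,6-dioxo-3,3a,4,6-tetrahydro-6aH-furo[3,4-c]pyrazol-6a-yl)hexadecan-2-yl acetate, cis-fused 1-pyrazoline (one of the two cis-fused diastereomers drawn; the other has both ring-fusion centres inverted) | CC(=O)O[C@@H](C)CCCCCCCCCCCCCC[C@]12N=NC[C@H]1C(=O)OC2=O | intermediate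
14 | (S)-2-(15-acetoxyhexadecyl)-3-methylmaleic anhydride, i.e. (S)-16-(4-methyl-2,5-dioxo-2,5-dihydrofuran-3-yl)hexadecan-2-yl acetate | CC(=O)O[C@@H](C)CCCCCCCCCCCCCCC1=C(C)C(=O)OC1=O | target

Total step count: 7. Longest linear sequence: 6 steps (steps 1–4, 6 and 7; step 5 is the separate one-step preparation of the dipole solution).

Steps most likely to fail

Step 6 (cycloaddition). The dipole may add in the reverse orientation, giving an adduct that tautomerises and no longer loses nitrogen cleanly. Diazomethane may also be consumed by O-methylation after adventitious ring opening of the anhydride. The fallback leaves the cycloaddition and builds the tetrasubstituted ring alkene with the methyl group already in place; it sets out from 6 and comes back at 14. Alkynol 6 would be converted into its dianion (n-BuLi, 2 equiv, THF, −78 °C) and C-methylated with MeI to (S)-nonadec-17-yn-2-ol F1. Acetylation (Ac2O, pyridine, DMAP) would give (S)-nonadec-17-yn-2-yl acetate F2. Nickel-catalysed reductive double carboxylation of this internal alkyne with CO2 (Ni(acac)2(bpy) cat., Zn powder, MgBr2, DMF, CO2 1 atm, rt), followed by acidification, should give (S,Z)-2-(15-acetoxyhexadecyl)-3-methylbut-2-enedioic acid F3. As a dialkylmaleic acid, F3 is expected to close spontaneously to 14.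

Step 7 (nitrogen extrusion). After loss of N2, ring closure to a cyclopropane or hydrogen migration toward C3 (exocyclic alkene) may compete with the desired shift to the new carbon. The fallback uses radical chemistry; it sets out from 8 and comes back at 14. Oxidative cleavage of the terminal alkyne (RuCl3 cat., NaIO4, CCl4–MeCN–H2O) would give (S)-16-acetoxyheptadecanoic acid F4. Esterification with N-hydroxypyridine-2-thione (DCC, DMAP, CH2Cl2, dark) would give the Barton ester 2-thioxopyridin-1(2H)-yl (S)-16-acetoxyheptadecanoate F5. Visible-light photolysis of F5 with excess citraconic anhydride (Barton decarboxylative radical addition) should add the primary alkyl radical to the unsubstituted alkene carbon and transfer the 2-pyridylthio group to the methyl-bearing carbon. This would give (2S)-16-[4-methyl-2,5-dioxo-4-(pyridin-2-ylsulfanyl)oxolan-3-yl]hexadecan-2-yl acetate F6. β-Elimination of pyridine-2-thiol (Et3N, CH2Cl2, rt to gentle warming) would then deliver 14.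

Step 4 (dicarbonylation). Carbonylation of the lipophilic alkyne in aqueous dioxane may be sluggish, with partial hydrolysis of the anhydride or over-carbonylation. The fallback makes the diester first and closes the ring afterwards by dehydration; it sets out from 8 and comes back at 10. Dicarbonylation in methanol (PdI2 cat., KI, CO/air, MeOH) would give dimethyl (Z)-2-[(15S)-15-acetoxyhexadecyl]but-2-enedioate F7. Saponification (LiOH, THF–H2O; then HCl) would give (Z)-2-[(15S)-15-hydroxyhexadecyl]but-2-enedioic acid F8. Heating F8 in Ac2O should close the anhydride and re-acetylate the alcohol in one operation, giving 10.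

Further compounds
F1 | step 6 | (S)-nonadec-17-yn-2-ol | C[C@H](O)CCCCCCCCCCCCCCC#CC
F2 | step 6 | (S)-nonadec-17-yn-2-yl acetate | CC(=O)O[C@@H](C)CCCCCCCCCCCCCCC#CC
F3 | step 6 | (S,Z)-2-(15-acetoxyhexadecyl)-3-methylbut-2-enedioic acid | CC(=O)O[C@@H](C)CCCCCCCCCCCCCC/C(C(=O)O)=C(C)/C(=O)O
F4 | step 7 | (S)-16-acetoxyheptadecanoic acid | CC(=O)O[C@@H](C)CCCCCCCCCCCCCCC(=O)O
F5 | step 7 | 2-thioxopyridin-1(2H)-yl (S)-16-acetoxyheptadecanoate | CC(=O)O[C@@H](C)CCCCCCCCCCCCCCC(=O)On1ccccc1=S
F6 | step 7 | (2S)-16-[4-methyl-2,5-dioxo-4-(pyridin-2-ylsulfanyl)oxolan-3-yl]hexadecan-2-yl acetate (mixture of ring diastereomers) | CC(=O)O[C@@H](C)CCCCCCCCCCCCCCC1C(=O)OC(=O)C1(C)Sc2ccccn2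
F7 | step 4 | dimethyl (Z)-2-[(15S)-15-acetoxyhexadecyl]but-2-enedioate | CC(=O)O[C@@H](C)CCCCCCCCCCCCCC/C(C(=O)OC)=C/C(=O)OC
F8 | step 4 | (Z)-2-[(15S)-15-hydroxyhexadecyl]but-2-enedioic acid | C[C@H](O)CCCCCCCCCCCCCC/C(C(=O)O)=C/C(=O)O
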